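**Remark on the chemistry.** The configuration is taken as drawn: (2S,3S,4R) at the oxolane and E at the cinnamate. Ring A on C2 is cis to the CH2O arm on C3, and the arylmethyl group on C4 is trans to that arm. All oxolane intermediates are cited with the locants of the target (O1, C2 to C5; C9 = CH2O on C3; C7' = benzylic CH2 on C4; ring A = arene on C2; ring B = arene on C7').

## Analysis of the target

The target 20 is a 2,3,4-trisubstituted oxolane (ring O1–C2–C3–C4–C5) of the 7,9'-epoxylignan type. C2 carries a guaiacyl ring (ring A), C3 a CH2O arm (C9) esterified with (E)-p-coumaric acid, C4 a guaiacylmethyl group (C7', ring B), and C5 is an unsubstituted CH2 next to O1. The three stereocentres are contiguous, and the cis C2/C3 pair is the crowded, less stable arrangement. The C2–O1 bond is a para-oxygenated benzylic ether: acid ionises it to a quinone-methide-like cation (epimerisation to the 2,3-trans series, Friedel–Crafts capture by ring B or reductive ring opening), and hydrogenolysis cleaves it too. The three free phenols are acidic and oxidisable, and the cinnamate is sensitive to base, hydride, organometallic reagents and hydrogenation. The difficulties are therefore to set the cis C2/C3 pair under kinetic control and keep it, to tell two nearly identical guaiacyl rings apart, and to acylate a primary alcohol in the presence of phenols. The strategy rests on one reading of the ring: O1–C5H2 is a formaldehyde unit (7); C2(ring A)–C3–C4 is the carbon chain of a 2-arylcyclopropane whose acceptor carbon is C4, with C7' as the remnant of a geminal diester; and ring A–C2–C3–C9 is the intact C6–C3 unit of coniferaldehyde 1.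

## Retrosynthetic reasoning

**Ester C9–O.** The acyl–oxygen bond of the C9 ester is cut first, giving triol 18 and acid 19. The ester goes on last because it would not survive the hydride, organomagnesium, acid and hydroxide steps that build and unmask the core. A redox-condensation (Mitsunobu) esterification activates only the aliphatic C9–OH of 18 and accepts only the carboxylic acid of 19 as nucleophile, so none of the three phenols needs a protecting group.

**Protecting groups.** 18 is the unmasked form of 16, in which each group has a task. Ring A carries its phenol as an aryl sulfonate, which makes that arene a poor cation stabiliser and is inert to hydride and organomagnesium reagents (an aryl carboxylate would withdraw electrons equally but would not survive those reagents). Ring B carries a silyl ether, which keeps it electron-rich. C9–O carries a bulky trialkylsilyl ether, which must stay in place as long as an ester sits cis to it on C4. Fluoride and then hydroxide remove all three while no ester is yet present.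

**C7'.** The C7'–H bond of 16 is traced to the carbinol 15, and 15 is cut between C7' and ring B into aldehyde 11 and the arylmagnesium reagent 14 (from bromide 13, from phenol 12). This cut puts ring B on a one-step side branch and lets C7' come from a carbonyl carbon. The forward deoxygenation passes through a C7' cation: the silyloxy group of ring B stabilises it, the sulfonate on ring A keeps C2–O1 from ionising under the same acid, and the trans placement of C9 and C7' stops the cation from closing a second ring onto the C9 oxygen.

**C4.** Aldehyde 11 is traced through its C4-epimer mixture 10 to ester 9, and 9 to the geminal diester 8 by adding back one methoxycarbonyl group. C4 is the one centre left to thermodynamic control: next to a formyl group it is epimerisable, and the face anti to the C3 arm (which is also the face away from ring A) is clearly the less crowded one. Cutting the diester down first and equilibrating at the aldehyde stage avoids strong base in the presence of the sulfonate.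

**O1–C2 and C4–C5 (key disconnection).** 8 is cut at O1–C2 and C4–C5 into cyclopropane 6 and formaldehyde 7. These two bonds flank the only unsubstituted ring carbon, and cutting them removes the ring and leaves a strained precursor whose two stereocentres are easier to make than those of the oxolane. The forward annulation has to open 6 at the aryl carbon with inversion, so that the trans cyclopropane becomes the cis C2/C3 oxolane, and it delivers C5 directly at the CH2 oxidation level.

**Cyclopropane.** 6 is the silyl ether of alcohol 5, which comes from aldehyde 4 by reduction. 4 is cut at the two ring bonds of the malonate carbon into enal 2 and bromomalonate 3. An iminium–enamine organocatalytic Michael addition/alkylation sets both stereocentres from the catalyst and gives the trans isomer. 2 is the sulfonate of coniferaldehyde 1, so ring A, C2, C3 and C9 arrive as one commercial unit.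

## Alternatives that were turned down

**Alternative 1:** Both C3–C9 and C4–C7' are disconnected on a chiral-pool butenolide, (R)-5-(trityloxymethyl)furan-2(5H)-one A1. In the forward key step a sulfur-stabilised carbanion at the carboxyl oxidation level adds to the β-carbon anti to the trityloxymethyl group, and the lactone enolate is then benzylated anti to the new substituent, giving the all-trans lactone A2 in one flask.
- For: the absolute configuration comes from the chiral pool, and the trans C3/C4 pair is set by dependable 1,2-induction. On that pair it is stronger than the chosen route, which relies on an equilibration.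
- Against: the centre that steers everything is not a usable target centre. Its side chain has to be cut off, and C2 with its aryl group, cis to C3, must then be made by carbonyl addition and ring closure with no stereospecific link to an existing centre. Unmasking the thio-orthoester, reducing the lactone and cleaving a glycol add many operations, so the route is clearly longer than twelve steps.
- Comparison: the chosen route makes C2 by a stereospecific substitution and has C5 at the right oxidation level from the start.

**Alternative 2:** C2–C3 and the lactone C–O bond are disconnected to the silylated aldehyde A3 and the γ-substituted 2-(methoxycarbonyl)allylboronate A4. The forward key step is an asymmetric allylboration through a chair transition state, followed by acylation of the resulting alkoxide on the ester to give the 4,5-cis α-methylene lactone A5.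
- For: it is convergent, and the closed transition state sets the cis C2/C3 pair directly. On this point it is as strong as or stronger than the chosen route, since it does not depend on substitution outrunning ionisation.
- Against: A4 needs a geometry-defined multistep synthesis, and ester-deactivated allylboronates react sluggishly, so enantiocontrol is substrate-dependent. After the key step the exocyclic methylene must still be arylated, C4 is set only by a later protonation or equilibration, and the lactone carbonyl must be reduced to CH2 under Lewis-acidic silane conditions while ring A is an electron-rich silyl ether, which invites ionisation at C2 and loss of the cis relationship.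
- Comparison: the step count is similar. The chosen route offers C5 as CH2 without a lactone reduction, a deactivated ring A throughout the acid steps, and absolute control from a robust organocatalytic reaction on a commercial enal.

**Alternative 3:** O1–C5 is disconnected by oxygen insertion into the prochiral cyclobutanone A6. The forward key step is an enantioselective Baeyer–Villiger oxidation (chiral Lewis acid with a peracid, or a monooxygenase) that selects one of two enantiotopic C(O)–CH2 bonds and gives the (R)-β-benzyl lactone A7.
- For: it gives very short access to a classic lignan lactone from a cheap allylarene. C9 can then be added by enolate alkylation anti to the benzyl group, and ring A by aryl addition to the lactone and reduction of the lactol. On step economy it is as strong as or stronger than the chosen route.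
- Against: the new centre is remote from the reacting carbonyl and carries a flexible benzyl group, so the enantiomeric purity is the weak point. The cis C2/C3 pair would rest on facial selectivity of hydride delivery to a planar 2-aryl oxocarbenium ion, which is also the intermediate through which the electron-rich product epimerises or is reduced further to a ring-opened compound.
- Comparison: the chosen route is about two steps longer, but it fixes C2 by inversion at a defined centre, and the aryl-bearing carbon never becomes a free cation.

Key step: step 5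

## Route

Step 1
Reactants: 1 coniferaldehyde
Product: 2 2-methoxy-4-[(E)-3-oxoprop-1-enyl]phenyl 4-methylbenzenesulfonate
Conditions: TsCl (1.1 equiv), Et3N, DMAP (cat.), CH2Cl2, 0 °C → rt
Reagents that add atoms: 4-methylbenzenesulfonyl chloride, Cc1ccc(S(=O)(=O)Cl)cc1
Why: O-sulfonylation of the phenol; the enal is untouched. The sulfonate is electron-withdrawing, inert to amines, hydride, Lewis and Brønsted acids and aryl Grignard reagents, and can be removed by hydroxide.

Step 2
Reactants: 2 coniferaldehyde tosylate; 3 dimethyl bromomalonate
Product: 4 dimethyl (2S,3R)-2-formyl-3-[3-methoxy-4-(tosyloxy)phenyl]cyclopropane-1,1-dicarboxylate (formyl trans to aryl)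
Conditions: (R)-2-[diphenyl(trimethylsilyloxy)methyl]pyrrolidine (20 mol%), 2,6-lutidine (1.1 equiv), CH2Cl2, 0 °C → rt
Reagents that add atoms: none
Why: Organocatalytic Michael-initiated ring closure (iminium–enamine domino Michael/α-alkylation). The diphenyl(silyloxy)methyl group of the (R)-catalyst shields one face of the E-iminium ion, so the bromomalonate should add to the β-Re face and make the aryl carbon R. The enamine then displaces bromide (3-exo-tet) to give the trans cyclopropane.

Step 3
Reactants: 4 formylcyclopropane diester
Product: 5 dimethyl (2S,3R)-2-(hydroxymethyl)-3-[3-methoxy-4-(tosyloxy)phenyl]cyclopropane-1,1-dicarboxylate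
Conditions: NaBH4 (1 equiv), MeOH/CH2Cl2 1:4, −40 °C, short reaction time; pH 7 buffer; crude product used directly
Reagents that add atoms: none
Why: Chemoselective borohydride reduction of the aldehyde; esters, sulfonate and cyclopropane are not attacked and no stereocentre is involved. Low temperature, neutral work-up and direct use keep the γ-hydroxy diester from closing to a cyclopropane-fused lactone.

Step 4
Reactants: 5 hydroxymethylcyclopropane diester
Product: 6 dimethyl (2R,3S)-2-[3-methoxy-4-(tosyloxy)phenyl]-3-[(triisopropylsilyloxy)methyl]cyclopropane-1,1-dicarboxylate (aryl trans to CH2OSi)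
Conditions: iPr3SiOTf (1.2 equiv), 2,6-lutidine (2 equiv), CH2Cl2, −78 °C
Reagents that add atoms: triisopropylsilyl trifluoromethanesulfonate, CC(C)[Si](C(C)C)(C(C)C)OS(=O)(=O)C(F)(F)F
Why: O-silylation with a silyl triflate is complete within minutes at −78 °C under non-nucleophilic conditions, so it outruns lactonisation. The triisopropylsilyl ether is chosen over a smaller silyl ether because it must survive a Lewis acid, hot chloride and trifluoroacetic acid.

Step 5
Reactants: 6 silyloxymethyl arylcyclopropane diester; 7 formaldehyde (charged as paraformaldehyde)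
Product: 8 dimethyl (2S,3S)-2-[3-methoxy-4-(tosyloxy)phenyl]-3-[(triisopropylsilyloxy)methyl]oxolane-4,4-dicarboxylate (aryl cis to CH2OSi)
Conditions: (CH2O)n (5 equiv), Sn(OTf)2 (20 mol%), ClCH2CH2Cl, 40 °C
Reagents that add atoms: none
Why: Sn(OTf)2 binds both ester carbonyls of 6 as a chelate and polarises the bond between the malonate carbon and the aryl-bearing carbon; the carbonyl oxygen of 7 displaces the malonate carbon from the rear of that bond (an SN2-like opening through an intimate ion pair), which forms O1–C2 and leaves a tin malonate enolate tethered to an O-alkylated oxocarbenium ion. The enolate carbon then adds to the oxocarbenium carbon and forms C4–C5; this closure of the oxolane is formally 5-endo-trig (enol-exo, Prins/aldol type) and is fast because the acceptor is a cation. The closest known reaction type is the Lewis-acid-catalysed (3+2) annulation of 2-arylcyclopropane-1,1-diesters with aldehydes, which transfers the configuration of the donor carbon with inversion and tolerates a further substituent on the third ring carbon. C2 is the only stereocentre that is made: it results from inversion of the R-configured aryl carbon of 6 (substrate control, stereospecific), C3 is not touched, so the trans cyclopropane must give the 2,3-cis oxolane; C5 carries two hydrogens and C4 two identical esters, so nothing else is at stake. Two selectivities are needed: cleavage of the aryl-substituted ring bond and not of the bond to the silyloxymethyl-bearing carbon, which is secured because only the benzylic carbon can carry positive charge, and substitution before ionisation, which is secured by the sulfonate that makes ring A a poor cation stabiliser. The same sulfonate protects the product, whose cis arrangement is the less stable one, from re-ionisation at C2 by the Lewis acid. An excess of 7 makes up for the low nucleophilicity of its oxygen.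

Step 6
Reactants: 8 oxolane geminal diester
Product: 9 methyl (2S,3S,4RS)-2-[3-methoxy-4-(tosyloxy)phenyl]-3-[(triisopropylsilyloxy)methyl]oxolane-4-carboxylate (both C4 epimers)
Conditions: NaCl (2 equiv), H2O (3 equiv), DMSO, 150 °C
Reagents that add atoms: none
Why: Krapcho dealkoxycarbonylation: chloride demethylates one ester by SN2, the carboxylate loses CO2 and the ester enolate is protonated, giving both C4 epimers, which converge in step 7. The medium is nearly neutral, so sulfonate and silyl ether should survive. Ring opening by β-elimination of O1 from the enolate is the reverse of a 5-endo-trig closure and is stereoelectronically slow.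

Step 7
Reactants: 9 oxolane monoester (C4 epimers)
Product: 11 (2S,3S,4R)-2-[3-methoxy-4-(tosyloxy)phenyl]-3-[(triisopropylsilyloxy)methyl]oxolane-4-carbaldehyde, via C4-epimeric aldehyde mixture 10 (not isolated)
Conditions: iBu2AlH (1.15 equiv), CH2Cl2, −78 °C; aq. potassium sodium tartrate; then DBU (0.2 equiv), CH2Cl2, rt
Reagents that add atoms: none
Why: Half-reduction of the methyl ester: the aluminium hemiacetal, chelated by O1, is stable at −78 °C and releases the aldehyde on work-up; sulfonate and silyl ether do not react. Base-mediated epimerisation of the α-formyl centre then places the formyl group on the face anti to the C3 arm and away from ring A (thermodynamic control), which should give the 3,4-trans aldehyde.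

Step 8
Reactants: 12 4-bromo-2-methoxyphenol
Product: 13 (4-bromo-2-methoxyphenoxy)(tert-butyl)dimethylsilane
Conditions: tBuMe2SiCl, imidazole, DMF, rt
Reagents that add atoms: tert-butyldimethylsilyl chloride, CC(C)(C)[Si](C)(C)Cl
Why: Standard silylation of a phenol. The aryl silyl ether tolerates magnesium insertion and keeps ring B electron-rich for step 10.

Step 9
Reactants: 13 silylated aryl bromide; 11 trans aldehyde
Product: 15 [4-(tert-butyldimethylsilyloxy)-3-methoxyphenyl]{(2S,3S,4R)-2-[3-methoxy-4-(tosyloxy)phenyl]-3-[(triisopropylsilyloxy)methyl]oxolan-4-yl}methanol as both C7' epimers, via arylmagnesium bromide 14 (not isolated)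
Conditions: 13, Mg (I2 cat.), THF, 50 °C; then 11, THF, −78 → −40 °C; aq. NH4Cl
Reagents that add atoms: none
Why: Grignard formation and 1,2-addition to the aldehyde, which at low temperature is faster than enolisation of the α-centre. Aryl sulfonates and silyl ethers are inert to ArMgBr without a transition-metal catalyst. The new carbinol centre forms unselectively and is removed in step 10.

Step 10
Reactants: 15 C7' carbinol
Product: 16 4-{(2S,3S,4R)-4-[4-(tert-butyldimethylsilyloxy)-3-methoxybenzyl]-3-[(triisopropylsilyloxy)methyl]oxolan-2-yl}-2-methoxyphenyl 4-methylbenzenesulfonate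
Conditions: Et3SiH (5 equiv), CF3CO2H (5 equiv), CH2Cl2, −40 → −20 °C
Reagents that add atoms: none
Why: Ionic hydrogenation: the acid ionises the carbinol to a cation stabilised by the para-silyloxy group of ring B, and the silane delivers hydride. The C2–O1 ether should stay intact because ring A is deactivated by the sulfonate, and the trans placement of C9 and C7' prevents capture of the cation by the C9 oxygen or by ring A. Any partial loss of a silyl group is harmless because step 11 removes them.

Step 11
Reactants: 16 protected lignan core
Product: 18 4-[(2S,3S,4R)-4-(4-hydroxy-3-methoxybenzyl)-3-(hydroxymethyl)oxolan-2-yl]-2-methoxyphenol, via diol tosylate 17 (not isolated)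
Conditions: Bu4NF (3 equiv), THF, 0 °C → rt; then KOH, MeOH/H2O, 60 °C; aq. NH4Cl
Reagents that add atoms: none
Why: Fluoride cleaves both silyl ethers, and hydroxide then cleaves the aryl sulfonate by attack at sulfur. No ester is present yet, and the phenolic oxolane tolerates base at this temperature, unlike acid. No stereocentre is touched.

Step 12
Reactants: 18 lignan triol; 19 p-coumaric acid
Product: 20 [(2S,3S,4R)-2-(4-hydroxy-3-methoxyphenyl)-4-(4-hydroxy-3-methoxybenzyl)oxolan-3-yl]methyl (E)-3-(4-hydroxyphenyl)prop-2-enoate
Conditions: PPh3 (1.5 equiv), iPrO2CN=NCO2iPr (1.5 equiv), 19 (1.5 equiv), THF, 0 °C → rt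
Reagents that add atoms: none
Why: Mitsunobu esterification: only the aliphatic C9–OH forms an alkoxyphosphonium ion, and the carboxylic acid, far more acidic than any phenol, supplies the nucleophile, so the ester should form without phenol protection. Substitution occurs at the primary CH2, so no stereocentre is involved, and the neutral conditions spare the C2–O1 ether and the E-alkene.

## Compound list

1 | coniferaldehyde, (E)-3-(4-hydroxy-3-methoxyphenyl)prop-2-enal | COc1cc(/C=C/C=O)ccc1O | starting material
2 | 2-methoxy-4-[(E)-3-oxoprop-1-enyl]phenyl 4-methylbenzenesulfonate | COc1cc(/C=C/C=O)ccc1OS(=O)(=O)c1ccc(C)cc1 | intermediate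
3 | dimethyl bromomalonate | COC(=O)C(Br)C(=O)OC | starting material
4 | dimethyl (2S,3R)-2-formyl-3-[3-methoxy-4-(tosyloxy)phenyl]cyclopropane-1,1-dicarboxylate, formyl trans to aryl | COC(=O)C1(C(=O)OC)[C@@H](c2ccc(OS(=O)(=O)c3ccc(C)cc3)c(OC)c2)[C@@H]1C=O | intermediate
5 | dimethyl (2S,3R)-2-(hydroxymethyl)-3-[3-methoxy-4-(tosyloxy)phenyl]cyclopropane-1,1-dicarboxylate | COC(=O)C1(C(=O)OC)[C@@H](c2ccc(OS(=O)(=O)c3ccc(C)cc3)c(OC)c2)[C@@H]1CO | intermediate
6 | dimethyl (2R,3S)-2-[3-methoxy-4-(tosyloxy)phenyl]-3-[(triisopropylsilyloxy)methyl]cyclopropane-1,1-dicarboxylate, aryl trans to CH2OSi | COC(=O)C1(C(=O)OC)[C@@H](c2ccc(OS(=O)(=O)c3ccc(C)cc3)c(OC)c2)[C@@H]1CO[Si](C(C)C)(C(C)C)C(C)C | intermediate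
7 | formaldehyde, charged as paraformaldehyde | C=O | starting material
8 | dimethyl (2S,3S)-2-[3-methoxy-4-(tosyloxy)phenyl]-3-[(triisopropylsilyloxy)methyl]oxolane-4,4-dicarboxylate (target locants), aryl cis to CH2OSi | COC(=O)C1(C(=O)OC)CO[C@H](c2ccc(OS(=O)(=O)c3ccc(C)cc3)c(OC)c2)[C@@H]1CO[Si](C(C)C)(C(C)C)C(C)C | intermediate
9 | methyl (2S,3S,4RS)-2-[3-methoxy-4-(tosyloxy)phenyl]-3-[(triisopropylsilyloxy)methyl]oxolane-4-carboxylate, both C4 epimers | COC(=O)C1CO[C@H](c2ccc(OS(=O)(=O)c3ccc(C)cc3)c(OC)c2)[C@@H]1CO[Si](C(C)C)(C(C)C)C(C)C | intermediate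
10 | (2S,3S,4RS)-2-[3-methoxy-4-(tosyloxy)phenyl]-3-[(triisopropylsilyloxy)methyl]oxolane-4-carbaldehyde, both C4 epimers | O=CC1CO[C@H](c2ccc(OS(=O)(=O)c3ccc(C)cc3)c(OC)c2)[C@@H]1CO[Si](C(C)C)(C(C)C)C(C)C | intermediate (not isolated)
11 | (2S,3S,4R)-2-[3-methoxy-4-(tosyloxy)phenyl]-3-[(triisopropylsilyloxy)methyl]oxolane-4-carbaldehyde, 2,3-cis and 3,4-trans | O=C[C@H]1CO[C@H](c2ccc(OS(=O)(=O)c3ccc(C)cc3)c(OC)c2)[C@@H]1CO[Si](C(C)C)(C(C)C)C(C)C | intermediate
12 | 4-bromo-2-methoxyphenol | COc1cc(Br)ccc1O | starting material
13 | (4-bromo-2-methoxyphenoxy)(tert-butyl)dimethylsilane | COc1cc(Br)ccc1O[Si](C)(C)C(C)(C)C | intermediate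
14 | [4-(tert-butyldimethylsilyloxy)-3-methoxyphenyl]magnesium bromide | COc1cc([Mg]Br)ccc1O[Si](C)(C)C(C)(C)C | intermediate (not isolated)
15 | [4-(tert-butyldimethylsilyloxy)-3-methoxyphenyl]{(2S,3S,4R)-2-[3-methoxy-4-(tosyloxy)phenyl]-3-[(triisopropylsilyloxy)methyl]oxolan-4-yl}methanol, both C7' epimers | COc1cc(C(O)[C@H]2CO[C@H](c3ccc(OS(=O)(=O)c4ccc(C)cc4)c(OC)c3)[C@@H]2CO[Si](C(C)C)(C(C)C)C(C)C)ccc1O[Si](C)(C)C(C)(C)C | intermediate
16 | 4-{(2S,3S,4R)-4-[4-(tert-butyldimethylsilyloxy)-3-methoxybenzyl]-3-[(triisopropylsilyloxy)methyl]oxolan-2-yl}-2-methoxyphenyl 4-methylbenzenesulfonate | COc1cc(C[C@H]2CO[C@H](c3ccc(OS(=O)(=O)c4ccc(C)cc4)c(OC)c3)[C@@H]2CO[Si](C(C)C)(C(C)C)C(C)C)ccc1O[Si](C)(C)C(C)(C)C | intermediate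
17 | 4-[(2S,3S,4R)-4-(4-hydroxy-3-methoxybenzyl)-3-(hydroxymethyl)oxolan-2-yl]-2-methoxyphenyl 4-methylbenzenesulfonate | COc1cc(C[C@H]2CO[C@H](c3ccc(OS(=O)(=O)c4ccc(C)cc4)c(OC)c3)[C@@H]2CO)ccc1O | intermediate (not isolated)
18 | 4-[(2S,3S,4R)-4-(4-hydroxy-3-methoxybenzyl)-3-(hydroxymethyl)oxolan-2-yl]-2-methoxyphenol | COc1cc(C[C@H]2CO[C@H](c3ccc(O)c(OC)c3)[C@@H]2CO)ccc1O | intermediate
19 | p-coumaric acid, (E)-3-(4-hydroxyphenyl)prop-2-enoic acid | O=C(O)/C=C/c1ccc(O)cc1 | starting material
20 | [(2S,3S,4R)-2-(4-hydroxy-3-methoxyphenyl)-4-(4-hydroxy-3-methoxybenzyl)oxolan-3-yl]methyl (E)-3-(4-hydroxyphenyl)prop-2-enoate | COc1cc(C[C@H]2CO[C@H](c3ccc(O)c(OC)c3)[C@@H]2COC(=O)/C=C/c2ccc(O)cc2)ccc1O | target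

## Step count and least certain steps

Total: 12 steps. Longest linear sequence: 11 steps (steps 1 to 7 and 9 to 12, from 1); step 8 is a one-step branch.

**Step 5 (key step).** The weakly basic oxygen of monomeric formaldehyde may capture the tin-activated cyclopropane too slowly, all the more so because the donor arene is deliberately deactivated. Competing processes are insertion of more than one formaldehyde unit from oligomers, desilylation by adventitious triflic acid followed by lactonisation, and, if a stronger Lewis acid such as Sc(OTf)3 is used to force the reaction, ionisation at the aryl carbon with loss of configuration. Fallback (from 6, back at 16): the formaldehyde annulation is given up and C5 is taken from one of the ester groups.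
- Sc(OTf)3-catalysed hydration of 6 (H2O, MeCN, 50 °C) should open the ring at the benzylic carbon with inversion, and the γ-hydroxy diester closes to methyl (2S,3S)-2-[3-methoxy-4-(tosyloxy)phenyl]-5-oxo-3-[(triisopropylsilyloxy)methyl]oxolane-4-carboxylate F1.
- Krapcho dealkoxycarbonylation (NaCl, wet DMSO) gives the 2,3-cis lactone (4S,5S)-5-[3-methoxy-4-(tosyloxy)phenyl]-4-[(triisopropylsilyloxy)methyl]dihydrofuran-2(3H)-one F2.
- The electrophile is made from vanillin: silylation gives 4-(tert-butyldimethylsilyloxy)-3-methoxybenzaldehyde F3, NaBH4 gives [4-(tert-butyldimethylsilyloxy)-3-methoxyphenyl]methanol F4, and PBr3 gives [4-(bromomethyl)-2-methoxyphenoxy](tert-butyl)dimethylsilane F5.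
- The lithium enolate of F2 (LiN(SiMe3)2, THF, −78 °C) is alkylated by F5 anti to the C3 arm, giving the 3,4-trans benzyl lactone F6.
- iBu2AlH at −78 °C reduces F6 to the lactol F7, and Et3SiH/BF3·OEt2 at −78 °C removes the anomeric hydroxyl to give 16.

**Step 10.** The acid may also ionise C2–O1 if the sulfonate does not deactivate ring A enough, which would epimerise C2 towards the trans series or allow Friedel–Crafts capture by ring B. The C7' cation may also lose the C4 proton, and reprotonation of the resulting styrene would scramble C4. Fallback (from 11, back at 16): the benzylic cation is avoided altogether. NaBH4 reduces 11 to the primary alcohol {(2S,3S)-2-[3-methoxy-4-(tosyloxy)phenyl]-3-[(triisopropylsilyloxy)methyl]oxolan-4-yl}methanol F8 (3,4-trans). I2, PPh3 and imidazole convert it into the iodide 4-{(2S,3S)-4-(iodomethyl)-3-[(triisopropylsilyloxy)methyl]oxolan-2-yl}-2-methoxyphenyl 4-methylbenzenesulfonate F9 (3,4-trans). Coupling of F9 with the arylmagnesium bromide 14 under Li2CuCl4 catalysis (THF, 0 °C) gives 16.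

**Step 7.** The aluminium hemiacetal may collapse early and be reduced further to the primary alcohol, the equilibration may stop at an insufficient trans preference, and prolonged base could open the ring by β-elimination of O1. Fallback (from 9, back at 15): the aldehyde is replaced by a ketone, which cannot be over-reduced and epimerises more readily. 9 is converted with MeNH(OMe)·HCl and iPrMgCl (THF, −20 °C) into the Weinreb amide (2S,3S)-N-methoxy-N-methyl-2-[3-methoxy-4-(tosyloxy)phenyl]-3-[(triisopropylsilyloxy)methyl]oxolane-4-carboxamide F10. Addition of 14 and equilibration with DBU give the 3,4-trans aryl ketone 4-{(2S,3S,4R)-4-[4-(tert-butyldimethylsilyloxy)-3-methoxybenzoyl]-3-[(triisopropylsilyloxy)methyl]oxolan-2-yl}-2-methoxyphenyl 4-methylbenzenesulfonate F11, which NaBH4 reduces to 15.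

**Step 12.** A phenol may compete as nucleophile for the activated C9 (aryl ether formation), substitution at the β-branched primary carbon may be slow, and separation from the phosphine oxide and the hydrazide may cost material. Fallback (from 18, back at 20): chemoselectivity is replaced by temporary phenol protection. Ac2O with aqueous NaOH at 0 °C acetylates only the two phenoxides of 18 and gives the diacetate 4-[(2S,3S,4R)-4-(4-acetoxy-3-methoxybenzyl)-3-(hydroxymethyl)oxolan-2-yl]-2-methoxyphenyl acetate F12. Carbodiimide/DMAP esterification with (E)-3-(4-acetoxyphenyl)prop-2-enoic acid F13 (from 19, Ac2O, pyridine) gives the triacetate ester F14, the 4-acetoxycinnamate of F12. Pyrrolidine in CH2Cl2 at rt cleaves the three aryl acetates much faster than the alkyl cinnamate and gives 20.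

## Further compounds

F1 | step 5 | methyl (2S,3S)-2-[3-methoxy-4-(tosyloxy)phenyl]-5-oxo-3-[(triisopropylsilyloxy)methyl]oxolane-4-carboxylate, C4 epimers | COC(=O)C1C(=O)O[C@H](c2ccc(OS(=O)(=O)c3ccc(C)cc3)c(OC)c2)[C@@H]1CO[Si](C(C)C)(C(C)C)C(C)C
F2 | step 5 | (4S,5S)-5-[3-methoxy-4-(tosyloxy)phenyl]-4-[(triisopropylsilyloxy)methyl]dihydrofuran-2(3H)-one, 4,5-cis | O=C1O[C@H](c2ccc(OS(=O)(=O)c3ccc(C)cc3)c(OC)c2)[C@H](CO[Si](C(C)C)(C(C)C)C(C)C)C1
F3 | step 5 | 4-(tert-butyldimethylsilyloxy)-3-methoxybenzaldehyde | COc1cc(C=O)ccc1O[Si](C)(C)C(C)(C)C
F4 | step 5 | [4-(tert-butyldimethylsilyloxy)-3-methoxyphenyl]methanol | COc1cc(CO)ccc1O[Si](C)(C)C(C)(C)C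
F5 | step 5 | [4-(bromomethyl)-2-methoxyphenoxy](tert-butyl)dimethylsilane | COc1cc(CBr)ccc1O[Si](C)(C)C(C)(C)C
F6 | step 5 | 3-[4-(tert-butyldimethylsilyloxy)-3-methoxybenzyl]-5-[3-methoxy-4-(tosyloxy)phenyl]-4-[(triisopropylsilyloxy)methyl]dihydrofuran-2(3H)-one, 3,4-trans and 4,5-cis | COc1cc(C[C@H]2C(=O)O[C@H](c3ccc(OS(=O)(=O)c4ccc(C)cc4)c(OC)c3)[C@@H]2CO[Si](C(C)C)(C(C)C)C(C)C)ccc1O[Si](C)(C)C(C)(C)C
F7 | step 5 | lactol of F6, 4-{4-[4-(tert-butyldimethylsilyloxy)-3-methoxybenzyl]-5-hydroxy-3-[(triisopropylsilyloxy)methyl]oxolan-2-yl}-2-methoxyphenyl 4-methylbenzenesulfonate, anomers | COc1cc(C[C@H]2C(O)O[C@H](c3ccc(OS(=O)(=O)c4ccc(C)cc4)c(OC)c3)[C@@H]2CO[Si](C(C)C)(C(C)C)C(C)C)ccc1O[Si](C)(C)C(C)(C)C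
F8 | step 10 | {(2S,3S)-2-[3-methoxy-4-(tosyloxy)phenyl]-3-[(triisopropylsilyloxy)methyl]oxolan-4-yl}methanol, 3,4-trans | OC[C@H]1CO[C@H](c2ccc(OS(=O)(=O)c3ccc(C)cc3)c(OC)c2)[C@@H]1CO[Si](C(C)C)(C(C)C)C(C)C
F9 | step 10 | 4-{(2S,3S)-4-(iodomethyl)-3-[(triisopropylsilyloxy)methyl]oxolan-2-yl}-2-methoxyphenyl 4-methylbenzenesulfonate, 3,4-trans | IC[C@H]1CO[C@H](c2ccc(OS(=O)(=O)c3ccc(C)cc3)c(OC)c2)[C@@H]1CO[Si](C(C)C)(C(C)C)C(C)C
F10 | step 7 | (2S,3S)-N-methoxy-N-methyl-2-[3-methoxy-4-(tosyloxy)phenyl]-3-[(triisopropylsilyloxy)methyl]oxolane-4-carboxamide, C4 epimers | CON(C)C(=O)C1CO[C@H](c2ccc(OS(=O)(=O)c3ccc(C)cc3)c(OC)c2)[C@@H]1CO[Si](C(C)C)(C(C)C)C(C)C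
F11 | step 7 | 4-{(2S,3S,4R)-4-[4-(tert-butyldimethylsilyloxy)-3-methoxybenzoyl]-3-[(triisopropylsilyloxy)methyl]oxolan-2-yl}-2-methoxyphenyl 4-methylbenzenesulfonate | COc1cc(C(=O)[C@H]2CO[C@H](c3ccc(OS(=O)(=O)c4ccc(C)cc4)c(OC)c3)[C@@H]2CO[Si](C(C)C)(C(C)C)C(C)C)ccc1O[Si](C)(C)C(C)(C)C
F12 | step 12 | 4-[(2S,3S,4R)-4-(4-acetoxy-3-methoxybenzyl)-3-(hydroxymethyl)oxolan-2-yl]-2-methoxyphenyl acetate | COc1cc(C[C@H]2CO[C@H](c3ccc(OC(C)=O)c(OC)c3)[C@@H]2CO)ccc1OC(C)=O
F13 | step 12 | (E)-3-(4-acetoxyphenyl)prop-2-enoic acid | CC(=O)Oc1ccc(/C=C/C(=O)O)cc1
F14 | step 12 | [(2S,3S,4R)-2-(4-acetoxy-3-methoxyphenyl)-4-(4-acetoxy-3-methoxybenzyl)oxolan-3-yl]methyl (E)-3-(4-acetoxyphenyl)prop-2-enoate | COc1cc(C[C@H]2CO[C@H](c3ccc(OC(C)=O)c(OC)c3)[C@@H]2COC(=O)/C=C/c2ccc(OC(C)=O)cc2)ccc1OC(C)=O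
A1 | alternative 1 | (R)-5-(trityloxymethyl)furan-2(5H)-one | O=C1O[C@@H](COC(c2ccccc2)(c2ccccc2)c2ccccc2)C=C1
A2 | alternative 1 | all-trans 3-[4-(tert-butyldimethylsilyloxy)-3-methoxybenzyl]-4-[tris(methylthio)methyl]-5-(trityloxymethyl)dihydrofuran-2(3H)-one | COc1cc(C[C@H]2C(=O)O[C@@H](COC(c3ccccc3)(c3ccccc3)c3ccccc3)[C@@H]2C(SC)(SC)SC)ccc1O[Si](C)(C)C(C)(C)C
A3 | alternative 2 | 4-(tert-butyldimethylsilyloxy)-3-methoxybenzaldehyde | COc1cc(C=O)ccc1O[Si](C)(C)C(C)(C)C
A4 | alternative 2 | methyl (E)-4-(tert-butyldimethylsilyloxy)-2-[(4,4,5,5-tetramethyl-1,3,2-dioxaborolan-2-yl)methyl]but-2-enoate, silyloxymethyl cis to the borylmethyl group | COC(=O)/C(CB1OC(C)(C)C(C)(C)O1)=C/CO[Si](C)(C)C(C)(C)C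
A5 | alternative 2 | 4,5-cis-5-[4-(tert-butyldimethylsilyloxy)-3-methoxyphenyl]-3-methylene-4-[(tert-butyldimethylsilyloxy)methyl]dihydrofuran-2(3H)-one | C=C1C(=O)O[C@H](c2ccc(O[Si](C)(C)C(C)(C)C)c(OC)c2)[C@@H]1CO[Si](C)(C)C(C)(C)C
A6 | alternative 3 | 3-[4-(tert-butyldimethylsilyloxy)-3-methoxybenzyl]cyclobutan-1-one | COc1cc(CC2CC(=O)C2)ccc1O[Si](C)(C)C(C)(C)C
A7 | alternative 3 | (R)-4-[4-(tert-butyldimethylsilyloxy)-3-methoxybenzyl]dihydrofuran-2(3H)-one | COc1cc(C[C@H]2COC(=O)C2)ccc1O[Si](C)(C)C(C)(C)C
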